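**Plan**

- Atom labels follow the thymol skeleton: arene C1–C6, C7 the benzylic CH2O on C1, the phenol oxygen on C3, C8 the quaternary oxirane carbon on C4, C9 the oxirane CH2, C10 the CH2OAc carbon.
- Retrosynthetic cuts, in order: the aryl angelate C–O bond; the oxirane bonds C8–C9 and C9–O (methylene transfer to a C8 ketone); the C10–OAc bond; the C4–C8 bond; the C7 isovalerate C–O bond.
- Enabling feature: the only ring to be made, the oxirane (O, C8, C9), is terminal and 2,2-disubstituted. C9 carries only two hydrogens, so it can arrive as CH2 from a sulfoxonium ylide at the carbonyl carbon C8 of an aryl ketone flanked by C4 and C10.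
- Forward order: silylation, reduction and isovalerylation set up C7; Stille coupling joins C8 to C4 as an enol ether; bromination and acetate displacement functionalise C10; the oxirane closes in step 8; the silyl group is exchanged for the angelate last.
- Stereochemistry: the single stereocentre C8 (R) is set in step 8 by a chiral lanthanum–lithium binaphthoxide catalyst that selects the ketone face. The Z alkene is bought with angelic acid and carried through two acyl transfers that use no nucleophilic catalyst.

Key step: step 8

Remark: the sense of induction of LaLi3(binaphthoxide)3 on an α-acetoxy ketone is not established. The ligand enantiomer to use is the one that exposes the Re face of the C8 carbonyl (O > CH2OAc > aryl); the two enantiomers are equally available, and a trial would show which is required.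

**Route**

Step 1
Reactants: 1 methyl 4-bromo-3-hydroxybenzoate
Product: 2 methyl 4-bromo-3-(triisopropylsilyloxy)benzoate
Conditions: TIPSCl, imidazole, DMF, rt
Reagents that add atoms: triisopropylsilyl chloride, CC(C)[Si](Cl)(C(C)C)C(C)C
Why: Imidazole-promoted O-silylation of the phenol (silyl ether formation); the bulky triisopropylsilyl ether should withstand acetate, the sulfoxonium ylide and the alkoxide of step 8 and still fall to fluoride at the end.

Step 2
Reactants: 2 methyl 4-bromo-3-(triisopropylsilyloxy)benzoate
Product: 3 [4-bromo-3-(triisopropylsilyloxy)phenyl]methanol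
Conditions: i-Bu2AlH (2.5 equiv), CH2Cl2, −78 to 0 °C; aqueous KNaC4H4O6 work-up
Reagents that add atoms: none
Why: Hydride reduction of the aryl ester to the benzylic alcohol (ester reduction with i-Bu2AlH), which at low temperature should leave the aryl bromide and the aryl silyl ether untouched.

Step 3
Reactants: 3 [4-bromo-3-(triisopropylsilyloxy)phenyl]methanol
Product: 4 4-bromo-3-(triisopropylsilyloxy)benzyl 3-methylbutanoate
Conditions: 3-methylbutanoyl chloride, Et3N, DMAP (cat.), CH2Cl2, 0 °C to rt
Reagents that add atoms: 3-methylbutanoyl chloride, CC(C)CC(=O)Cl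
Why: Nucleophile-catalysed esterification of the only free hydroxyl group with an acid chloride installs the C7 isovalerate before any base-sensitive group is present.

Step 4
Reactants: 4 4-bromo-3-(triisopropylsilyloxy)benzyl 3-methylbutanoate; 5 tributyl(1-ethoxyvinyl)stannane
Product: 6 4-(1-ethoxyvinyl)-3-(triisopropylsilyloxy)benzyl 3-methylbutanoate
Conditions: 5 (1.3 equiv), PdCl2(PPh3)2 (5 mol%), toluene, 100 °C; filtration through Et3N-deactivated silica
Reagents that add atoms: none
Why: Stille coupling of the aryl bromide with the α-ethoxyvinylstannane forms the C4–C8 bond under neutral, fluoride-free conditions that spare the silyl ether and the ester, and delivers C8 as a masked acyl group.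

Step 5
Reactants: 6 4-(1-ethoxyvinyl)-3-(triisopropylsilyloxy)benzyl 3-methylbutanoate
Product: 7 4-(2-bromoacetyl)-3-(triisopropylsilyloxy)benzyl 3-methylbutanoate
Conditions: NBS (1.0 equiv), THF/H2O (4:1), 0 °C
Reagents that add atoms: N-bromosuccinimide, O=C1CCC(=O)N1Br; water, O
Why: Electrophilic bromination of the enol ether, capture of the oxocarbenium ion by water and loss of ethanol (bromination–hydrolysis of an enol ether) should give the bromomethyl ketone, the enol ether being far more nucleophilic than the silyloxyarene.

Step 6
Reactants: 7 4-(2-bromoacetyl)-3-(triisopropylsilyloxy)benzyl 3-methylbutanoate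
Product: 8 4-(2-acetoxyacetyl)-3-(triisopropylsilyloxy)benzyl 3-methylbutanoate
Conditions: KOAc (1.5 equiv), DMF, 0 °C to rt
Reagents that add atoms: potassium acetate, CC(=O)[O-].[K+]
Why: SN2 displacement of the phenacyl-type bromide by acetate (nucleophilic substitution), accelerated by the adjacent carbonyl group, installs the C10 acetate.

Step 7
Reactants: 9 trimethylsulfoxonium chloride
Product: 10 dimethylsulfoxonium methylide
Conditions: NaH (1.0 equiv), THF, reflux; filtration under argon; used as a titrated THF solution
Reagents that add atoms: none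
Why: Deprotonation of the sulfoxonium salt by NaH (Corey–Chaykovsky ylide generation) gives a THF solution from which insoluble NaCl is filtered, so that no foreign salt disturbs the lanthanum–lithium catalyst of step 8.

Step 8
Reactants: 8 4-(2-acetoxyacetyl)-3-(triisopropylsilyloxy)benzyl 3-methylbutanoate; 10 dimethylsulfoxonium methylide
Product: 12 4-[(2R)-2-(acetoxymethyl)oxiran-2-yl]-3-(triisopropylsilyloxy)benzyl 3-methylbutanoate, via sulfoxonium betaine 11 (not isolated)
Conditions: 10 (1.2 equiv, slow addition), LaLi3[1,1'-binaphthalene-2,2'-diolate]3 (5–10 mol%, using the enantiomer that gives the (R)-oxirane), tris(2,4,6-trimethoxyphenyl)phosphine oxide (5–10 mol%), 5 Å molecular sieves, THF, rt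
Reagents that add atoms: none
Why: Proposed new method: the nucleophilic CH2 of 10 should add to the C8 carbonyl of 8 while the ketone is bound to the Lewis-acidic lanthanum centre and the ylide is positioned by a lithium binaphthoxide arm (the phosphine oxide on lanthanum tightening the pocket), giving betaine 11, whose alkoxide then displaces dimethyl sulfoxide from C9. The closest known reaction is the catalytic asymmetric Corey–Chaykovsky epoxidation of aryl methyl ketones with this ylide and the same LaLi3 tris(binaphthoxide)/triarylphosphine oxide system; a ketone whose second substituent is CH2OAc has not been shown in it, which is why the step is labelled. The oxirane closes in a 3-exo-tet mode (C9–O bond) after the C8–C9 bond has formed. The new stereocentre C8 is controlled by the catalyst alone, which has to expose the Re face of the ketone (O > CH2OAc > aryl) so that (R)-12 results, CH2OAc occupying the site that methyl takes in the known substrates. The step needs chemoselectivity for the ketone over the two alkyl esters, the aryl silyl ether and the C10 protons: the α-acyloxy group raises the electrophilicity of the hindered ketone, the stabilised sulfoxonium ylide is a weak base and a poor acylation partner for unactivated alkyl esters at room temperature, and the triisopropylsilyl group is too bulky to migrate readily to the alkoxide of 11 before ring closure.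

Step 9
Reactants: 13 angelic acid [(Z)-2-methylbut-2-enoic acid], two molecules
Product: 14 angelic anhydride [(Z)-2-methylbut-2-enoic anhydride]
Conditions: 13 (2.0 equiv), DCC (1.0 equiv), CH2Cl2, 0 °C; filtration of the urea
Reagents that add atoms: angelic acid (the second molecule of 13), C/C=C(/C)C(=O)O
Why: Carbodiimide-mediated dehydration (anhydride formation): DCC converts one molecule of 13 into its O-acylisourea, which the carboxylate of a second molecule of 13 acylates to give the symmetrical anhydride and dicyclohexylurea; neither an acid chloride nor a nucleophilic catalyst is involved, so the Z alkene should be preserved.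

Step 10
Reactants: 12 4-[(2R)-2-(acetoxymethyl)oxiran-2-yl]-3-(triisopropylsilyloxy)benzyl 3-methylbutanoate; 14 angelic anhydride
Product: 16 2-[(2R)-2-(acetoxymethyl)oxiran-2-yl]-5-[(3-methylbutanoyloxy)methyl]phenyl (Z)-2-methylbut-2-enoate (CNP0212475.1), via tetrabutylammonium phenoxide 15 (not isolated)
Conditions: Bu4NF (1.05 equiv), THF, −20 °C; then 14 (1.5 equiv), −20 to 0 °C
Reagents that add atoms: none
Why: Fluoride cleavage of the aryl silyl ether followed in the same flask by O-acylation of the phenoxide with the anhydride (desilylation–acylation) should trap the phenoxide at low temperature before it can attack the neighbouring oxirane or the acetate; acylation of an oxyanion by the anhydride without a pyridine-type catalyst is the mode expected to keep the angelate from isomerising to the tiglate, and C8 is not touched.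

**Compound list**

1 | methyl 4-bromo-3-hydroxybenzoate | COC(=O)c1ccc(Br)c(O)c1 | starting material
2 | methyl 4-bromo-3-(triisopropylsilyloxy)benzoate | COC(=O)c1ccc(Br)c(O[Si](C(C)C)(C(C)C)C(C)C)c1 | intermediate
3 | [4-bromo-3-(triisopropylsilyloxy)phenyl]methanol | OCc1ccc(Br)c(O[Si](C(C)C)(C(C)C)C(C)C)c1 | intermediate
4 | 4-bromo-3-(triisopropylsilyloxy)benzyl 3-methylbutanoate | CC(C)CC(=O)OCc1ccc(Br)c(O[Si](C(C)C)(C(C)C)C(C)C)c1 | intermediate
5 | tributyl(1-ethoxyvinyl)stannane | CCCC[Sn](CCCC)(CCCC)C(=C)OCC | starting material
6 | 4-(1-ethoxyvinyl)-3-(triisopropylsilyloxy)benzyl 3-methylbutanoate | CC(C)CC(=O)OCc1ccc(C(=C)OCC)c(O[Si](C(C)C)(C(C)C)C(C)C)c1 | intermediate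
7 | 4-(2-bromoacetyl)-3-(triisopropylsilyloxy)benzyl 3-methylbutanoate | CC(C)CC(=O)OCc1ccc(C(=O)CBr)c(O[Si](C(C)C)(C(C)C)C(C)C)c1 | intermediate
8 | 4-(2-acetoxyacetyl)-3-(triisopropylsilyloxy)benzyl 3-methylbutanoate | CC(C)CC(=O)OCc1ccc(C(=O)COC(C)=O)c(O[Si](C(C)C)(C(C)C)C(C)C)c1 | intermediate
9 | trimethylsulfoxonium chloride | C[S+](C)(C)=O.[Cl-] | starting material
10 | dimethylsulfoxonium methylide | C[S+](C)(=O)[CH2-] | intermediate
11 | (S)-configured sulfoxonium betaine from addition of 10 to C8 of 8 (not isolated) | CC(C)CC(=O)OCc1ccc([C@]([O-])(COC(C)=O)C[S+](C)(C)=O)c(O[Si](C(C)C)(C(C)C)C(C)C)c1 | intermediate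
12 | 4-[(2R)-2-(acetoxymethyl)oxiran-2-yl]-3-(triisopropylsilyloxy)benzyl 3-methylbutanoate | CC(C)CC(=O)OCc1ccc([C@]2(COC(C)=O)CO2)c(O[Si](C(C)C)(C(C)C)C(C)C)c1 | intermediate
13 | angelic acid, (Z)-2-methylbut-2-enoic acid | C/C=C(/C)C(=O)O | starting material
14 | angelic anhydride, (Z)-2-methylbut-2-enoic anhydride | C/C=C(/C)C(=O)OC(=O)/C(C)=C\C | intermediate
15 | tetrabutylammonium 2-[(2R)-2-(acetoxymethyl)oxiran-2-yl]-5-[(3-methylbutanoyloxy)methyl]phenoxide (not isolated) | CCCC[N+](CCCC)(CCCC)CCCC.CC(C)CC(=O)OCc1ccc([C@]2(COC(C)=O)CO2)c([O-])c1 | intermediate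
16 | 2-[(2R)-2-(acetoxymethyl)oxiran-2-yl]-5-[(3-methylbutanoyloxy)methyl]phenyl (Z)-2-methylbut-2-enoate (CNP0212475.1) | C/C=C(/C)C(=O)Oc1cc(COC(=O)CC(C)C)ccc1[C@]1(COC(C)=O)CO1 | target

**Summary**

Total step count: 10. Longest linear sequence: 8 steps (steps 1–6, 8 and 10); steps 7 and 9 prepare the two reagents 10 and 14.

Steps most likely to fail:

Step 8. The catalyst may discriminate poorly between the faces of a ketone whose small substituent is CH2OAc and can itself bind lithium. Ylide may also be lost to deprotonation at C10 or to attack at the acetate, and the alkoxide of the betaine may start acetyl or silyl migration before it closes the ring. The fallback makes the oxirane by oxygen transfer to a C8=C9 alkene instead of methylene transfer to a ketone, and sets out from bromide 4. Stille coupling of 4 with 2-(tributylstannyl)prop-2-en-1-ol [PdCl2(PPh3)2, toluene, 90 °C] would give 4-(3-hydroxyprop-1-en-2-yl)-3-(triisopropylsilyloxy)benzyl 3-methylbutanoate F1. Sharpless asymmetric epoxidation [Ti(Oi-Pr)4, L-(+)-diethyl tartrate, t-BuOOH, 4 Å molecular sieves, CH2Cl2, −20 °C], with the tartrate that gives (S)-glycidols from 2-substituted allyl alcohols, would give 4-[(2S)-2-(hydroxymethyl)oxiran-2-yl]-3-(triisopropylsilyloxy)benzyl 3-methylbutanoate F2. Acetylation (Ac2O, pyridine, 0 °C) changes only the descriptor and brings the sequence back to 12.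

Step 10. The phenoxide set free next to the oxirane may open the ring or racemise C8 through a quinone methide, may take over the C10 acetyl group, or the angelate may isomerise from Z to E during acyl transfer. The fallback puts the aryl ester in place before the oxirane exists and sets out from ketone 8. Buffered desilylation (Bu4NF/AcOH, THF, 0 °C) would give the hydrogen-bonded phenol 4-(2-acetoxyacetyl)-3-hydroxybenzyl 3-methylbutanoate F3. Acylation with 14 (Et3N, CH2Cl2, 0 °C) would give 2-(2-acetoxyacetyl)-5-[(3-methylbutanoyloxy)methyl]phenyl (Z)-2-methylbut-2-enoate F4. Takai–Lombardo methylenation of the ketone (Zn, CH2Br2, TiCl4, THF, 0 °C to rt), which is non-basic and tolerates esters, would give 2-(3-acetoxyprop-1-en-2-yl)-5-[(3-methylbutanoyloxy)methyl]phenyl (Z)-2-methylbut-2-enoate F5. Shi-type epoxidation of the 1,1-disubstituted styrene alkene would then arrive directly at 16. It would use a carbohydrate-derived, oxazolidinone-fused chiral ketone of the kind applied to 1,1-disubstituted alkenes, in the enantiomeric series that leads to the (R)-oxirane, with buffered KHSO5 (as 2KHSO5·KHSO4·K2SO4) at 0 °C. The electron-poor angelate alkene should be left alone.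

Step 6. Acetate may cleave the aryl silyl ether, which is activated by the ortho acyl group, and the phenoxide so formed would then cyclise onto the bromomethyl ketone. The fallback avoids both the bromide and an anionic nucleophile and sets out from enol ether 6. Oxidation of the enol ether with dimethyldioxirane (acetone, −20 °C) and aqueous work-up at pH 7 (Rubottom-type oxidation; the epoxy ether collapses with loss of ethanol) would give 4-(2-hydroxyacetyl)-3-(triisopropylsilyloxy)benzyl 3-methylbutanoate F6. Acetylation (Ac2O, pyridine, 0 °C) then returns to 8.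

**Further compounds**

F1 | step 8 | 4-(3-hydroxyprop-1-en-2-yl)-3-(triisopropylsilyloxy)benzyl 3-methylbutanoate | CC(C)CC(=O)OCc1ccc(C(=C)CO)c(O[Si](C(C)C)(C(C)C)C(C)C)c1
F2 | step 8 | 4-[(2S)-2-(hydroxymethyl)oxiran-2-yl]-3-(triisopropylsilyloxy)benzyl 3-methylbutanoate | CC(C)CC(=O)OCc1ccc([C@]2(CO)CO2)c(O[Si](C(C)C)(C(C)C)C(C)C)c1
F3 | step 10 | 4-(2-acetoxyacetyl)-3-hydroxybenzyl 3-methylbutanoate | CC(C)CC(=O)OCc1ccc(C(=O)COC(C)=O)c(O)c1
F4 | step 10 | 2-(2-acetoxyacetyl)-5-[(3-methylbutanoyloxy)methyl]phenyl (Z)-2-methylbut-2-enoate | C/C=C(/C)C(=O)Oc1cc(COC(=O)CC(C)C)ccc1C(=O)COC(C)=O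
F5 | step 10 | 2-(3-acetoxyprop-1-en-2-yl)-5-[(3-methylbutanoyloxy)methyl]phenyl (Z)-2-methylbut-2-enoate | C/C=C(/C)C(=O)Oc1cc(COC(=O)CC(C)C)ccc1C(=C)COC(C)=O
F6 | step 6 | 4-(2-hydroxyacetyl)-3-(triisopropylsilyloxy)benzyl 3-methylbutanoate | CC(C)CC(=O)OCc1ccc(C(=O)CO)c(O[Si](C(C)C)(C(C)C)C(C)C)c1
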